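# Proposed total synthesis of CNP0161834.1 (compound 30)

## Analysis of the target

Compound 30 is a 6,7-seco-kaurane: a cyclohexane ring A (C1–C5, C10) is spiro-fused at C10 to a δ-lactone (C10–C20–O–C7–C8–C9), and the C8–C9 bond of this lactone is shared with the six-membered ring C of a bicyclo[3.2.1]octane whose five-membered ring D (C8, C14, C13, C16, C15) carries the C15 ketone. There are seven stereocentres (C1, C5, C8, C9, C10, C13, C16); two of them, C8 and C10, are quaternary and are separated only by C9. On ring A the C1 acetoxy group, the lactone carbon C20 and the C5 carboxyl group are all cis and C9 is trans to them; the lactone and ring C are cis-fused, with C11 and C14 on the C1 side of the lactone and H9 cis to C15; C13 is tied to C8 by the two-carbon bridge; the C16 methyl group lies on the endo face of ring D, cis to C12. C16 is α to the ketone and can epimerise, and the endo methyl group is expected to be the less stable arrangement. The sensitive groups are the secondary acetate, the lactone (a free C1 hydroxyl could take over the acyl group from O20), the β-keto lactone unit at C8 (open to retro-Claisen cleavage by hard nucleophiles) and the free acid. The difficulty is the spiro quaternary centre C10 with three stereogenic neighbours (C1, C5, C9), followed by the second quaternary centre C8. The strategy rests on two facts: with a C8=C9 double bond in place, C10 is the γ-carbon of the C7 lactone carbonyl, and C10 is bonded to the carbinol carbon C1. Ring A can therefore be closed last at C10 by γ-attack of a lactone dienolate on a C1 aldehyde, and the same C8=C9 bond then serves as a doubly activated dienophile for ring C.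

## Retrosynthetic reasoning

**C16, C6 and C12 (30 back to 25).** The last operations are changes of functional groups. Because C16 is the one centre that can epimerise and 30 carries its methyl group on the crowded endo side, C16 is set in the final step, by protonation of the C15 enol derivative 29 of acid 28 from the open exo face. Acid 28 comes from tert-butyl ester 27. The C12 methylene group of 27 comes from the C12 ketone of 25 through dithiolane 26; this oxygen is a leftover of the way ring C is made.

**C13–C16, ring D (25 back to 23).** In 25 the bond C13–C16 joins the α-carbons of two ketones, so it is cut as an oxidative coupling of two enol derivatives (24). The cut is made here because the C12=C13 position of the enol ether in 23 is fixed by the preceding cycloaddition, and because the bridge can only form on the face of ring C that carries the C8 acyl group, which fixes C13. The forward reaction has to join C16 to C13 and not to C11.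

**C8–C14 and C9–C11, ring C (23 back to 21 and 22).** Both bonds are cut in one Diels–Alder disconnection. This returns the unsaturated acyl lactone 21, whose C8=C9 bond is activated by the lactone and the ketone, and diene 22. The gain is the quaternary centre C8, the C8/C9 cis relationship, and an oxygen on C12 exactly where the ring D closure needs an enol ether. The forward reaction must add to the face of the lactone that carries C1.

**Acetate (21 back to 20).** The acetyl group is removed to give alcohol 20; in the forward direction it is put on at once, so that O1 cannot attack C7.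

**C1–C10, ring A (20 back to 18), the key disconnection.** Cutting C1–C10 in 20 is a retro-vinylogous aldol. It removes ring A, the quaternary spiro centre and the carbinol centre in one stroke and leaves aldehyde 18, in which C5 is the only stereocentre that matters, because C10 becomes planar in dienolate 19. Other ring A bonds would not use the γ-relationship of C10 to C7, and would leave the quaternary centre to be made intermolecularly. The forward reaction has to attack through C10 (not C8), on the correct face of C10, and place the C1 oxygen cis to C20.

**Lactone and C8=C9 (18 back to 13 and 14).** Aldehyde 18 is unmasked from acetal 17. The C8=C9 bond of 17 is cut as an intramolecular Knoevenagel condensation of aldehyde 16, made by ozonolysis of the propenyl group of keto ester 15. Ester 15 comes from alcohol 13 and keto ester 14 by transesterification at O20. Making the ester bond first turns the condensation into a six-membered ring closure, which suits the hindered α-branched aldehyde.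

**C5–C10 (13 back to 8).** Alcohol 13 comes from ester 12 and acid 11. The bond C5–C10 of 11 links the α-carbon of an ester to a branched allylic carbon, a 1,4-dioxygenated pattern that enolate alkylation cannot supply but a [3,3] shift can: Ireland–Claisen rearrangement of ester 8 through ketene acetal 9 and silyl ester 10. This is also the place where the absolute configuration enters, by transfer of chirality from the carbinol centre of 8 to C5.

**Building blocks (8 back to 1, 2, 4, 5).** Ester 8 is assembled from the Meldrum's acid derivative 6 and alcohol 3 via half ester 7. Compound 6 comes from conjugate addition of Grignard reagent 4 to 5, which forms C3–C4 and the gem-dimethyl quaternary carbon and brings C1 as an acetal. Alcohol 3 comes from 1 and 2 by cross-metathesis, so the only source of chirality in the route is 1.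

## Alternatives that were turned down

**Alternative 1:** Here the bonds C5–C10 and C8–C9 are cut together after ring B has been restored (C6–C7) as a sacrificial ring. The forward key step is a transannular Diels–Alder reaction in a 14-membered ring, between a C5=C6–C7=C8 diene and a C9=C10 enoate, giving the tricyclic ester A1 with rings A, B and C closed at once.
- For it: the alkene geometries fix C5, C8, C9 and C10 in a single step, and the quaternary centre C10 is formed by a reaction that is entropically well set up. On the control of C10 this is stronger than the chosen route, which relies on one neighbouring stereocentre.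
- Against it: the macrocycle has a gem-dimethyl carbon next to the diene terminus and a fully substituted dienophile carbon, and it is long to make. A1 is also far from the target. Ring B must be cleaved at C6=C7, the C20 ester reduced and re-lactonised onto C7, and C8 (still tertiary in A1) made quaternary while three more carbons and ring D are added.
- Comparison: the chosen strategy keeps the lactone from the start and uses it twice as an activating group (dienolate, then dienophile), so no ring is made only to be broken and the oxidation levels of C6, C7 and C20 are never changed.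

**Alternative 2:** Here the bond C10–C20 is cut and C20 is delivered from the C1 oxygen. The forward key step is a 5-exo addition of an α-silyl methyl radical, generated from a (bromomethyl)dimethylsilyl ether on O1, to C10 of a C5=C10 enoate, followed by reduction of the C5 radical, giving siloxane A2.
- For it: the tether guarantees that C20 ends cis to O1, which is more certain than the aldol-based control of C1 in the chosen route. Rings C and D with C8, C9, C13 and C16 are already present, so the steps after A2 are few (oxidative cleavage of the C–Si bond, lactonisation, acetylation, ester cleavage).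
- Against it: the substrate is a tetrasubstituted enoate bonded at C10 to a complete bicyclo[3.2.1]octane with a quaternary C8. It needs two enantiopure halves and a C9–C10 bond between hindered partners. The radical must add to a fully substituted carbon flanked by C4 and C9, and C5 is set only by hydrogen transfer (correctable by epimerisation).
- Comparison: the chosen route is linear and draws all stereocentres from one purchased carbinol, and it makes ring A and the C1 carbinol in the same step instead of carrying them through a fragment coupling.

**Alternative 3:** Here the bond C8–C9 is cut and ring C is closed by ring contraction. The forward key step is a [3,3] rearrangement of the silyl ketene acetal of a δ-lactone (C7, C8, C14, C13, C12, O) bearing an (E)-C9=C11 alkenyl group on C12, giving the cyclohexene acid A3.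
- For it: the boat-like transition state of the lactone enolate Claisen rearrangement relays the C12 configuration to C8 and C9 and fixes them relative to C13. This relay is stronger than the facial selectivity on which the Diels–Alder step of the chosen route depends.
- Against it: the step presupposes ring A with C1, C5 and the quaternary C10, so the hardest part of the molecule is left to earlier chemistry. The new centre C9 forms next to C10 with face selection that rests on an acyclic conformation. A3 still has a tertiary C8, so ring D has to be closed onto C8 afterwards, the C11=C12 bond reduced, the benzyl-type ether removed and the lactone closed.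
- Comparison: the chosen strategy forms the spiro centre in its key step and makes C8 quaternary in the cycloaddition that builds ring C, which saves the separate construction of both quaternary centres.

Key step: step 10

Remark: atoms are numbered as in the kaurane skeleton (C17 is the methyl carbon on C16). Either C10 epimer of 13–18 serves, because C10 becomes planar in 19. Compounds 1, 2, 4, 5, 14 and 22 are taken as purchased.

## Route

Step 1
Reactants: 1 (S)-but-3-en-2-ol; 2 allyloxy(tert-butyl)dimethylsilane
Product: 3 (2S,3E)-5-[(tert-butyldimethylsilyl)oxy]pent-3-en-2-ol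
Conditions: 2 (3 equiv), second-generation Grubbs catalyst RuCl2(H2IMes)(PCy3)(=CHPh) (3 mol %), CH2Cl2, 40 °C
Reagents that add atoms: none
Why: Olefin cross-metathesis of a secondary allylic alcohol with an excess of an allyl ether; the carbinol centre is not touched. A minor Z isomer can be carried on, since the alkene geometry only decides C10 later.

Step 2
Reactants: 4 [2-(1,3-dioxolan-2-yl)ethyl]magnesium bromide; 5 2,2-dimethyl-5-(propan-2-ylidene)-1,3-dioxane-4,6-dione
Product: 6 5-[4-(1,3-dioxolan-2-yl)-2-methylbutan-2-yl]-2,2-dimethyl-1,3-dioxane-4,6-dione
Conditions: CuBr·SMe2 (5 mol %), THF, −20 → 0 °C; aq. NH4Cl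
Reagents that add atoms: none
Why: Copper-catalysed conjugate addition of a Grignard reagent to an alkylidene Meldrum's acid, an acceptor reactive enough to take a nucleophile at a β,β-disubstituted carbon. It forms C3–C4 and the gem-dimethyl carbon C4 and brings C1 as a dioxolane.

Step 3
Reactants: 6; 3
Product: 8 (2S,3E)-5-[(tert-butyldimethylsilyl)oxy]pent-3-en-2-yl 5-(1,3-dioxolan-2-yl)-3,3-dimethylpentanoate, via malonic half ester 7 (not isolated)
Conditions: pyridine, Cu powder (cat.), 110 °C
Reagents that add atoms: none
Why: Alcoholysis of the Meldrum's acid ring with loss of acetone, then decarboxylation of the half ester, the standard conversion of 5-monoalkyl Meldrum's acids into esters. The basic medium keeps the acetal and the silyl ether.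

Step 4
Reactants: 8
Product: 11 (2S)-2-{(2R,3E)-1-[(tert-butyldimethylsilyl)oxy]pent-3-en-2-yl}-5-(1,3-dioxolan-2-yl)-3,3-dimethylpentanoic acid, via silyl ketene acetal 9 (not isolated), via trimethylsilyl ester 10 (not isolated)
Conditions: LiN(i-Pr)2, Me3SiCl, Et3N, THF, −78 °C; then 25 → 60 °C; aq. NH4Cl
Reagents that add atoms: none
Why: Ireland–Claisen rearrangement. Kinetic deprotonation in THF should give the (E)-ketene acetal 9 (bulky α-substituent cis to the allyloxy oxygen), which rearranges through a chair with the carbinol methyl group equatorial; the (S)-carbinol centre is thereby transferred to C5 (S) and, incidentally, to C10 (R). The C5 epimer that would come from the (Z)-ketene acetal or a boat is a diastereomer and is removed by chromatography at the stage of 12.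

Step 5
Reactants: 11
Product: 12 tert-butyl (2S)-2-{(2R,3E)-1-[(tert-butyldimethylsilyl)oxy]pent-3-en-2-yl}-5-(1,3-dioxolan-2-yl)-3,3-dimethylpentanoate
Conditions: Me2NCH(OtBu)2, toluene, 80 °C
Reagents that add atoms: N,N-dimethylformamide di-tert-butyl acetal, CN(C)C(OC(C)(C)C)OC(C)(C)C
Why: O-alkylation of the carboxylic acid by a tert-butyl cation donor; it does not need attack at the hindered acyl carbon and is neutral, so acetal and silyl ether survive. The tert-butyl ester is chosen because it will not lactonise with O20 or, later, with O1.

Step 6
Reactants: 12
Product: 13 tert-butyl (2S)-5-(1,3-dioxolan-2-yl)-2-[(2R,3E)-1-hydroxypent-3-en-2-yl]-3,3-dimethylpentanoate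
Conditions: HF·pyridine, pyridine, THF, 0 → 25 °C
Reagents that add atoms: none
Why: Fluoride cleavage of a primary silyl ether under buffered conditions that leave the dioxolane and the tert-butyl ester.

Step 7
Reactants: 13; 14 methyl 3-oxopentanoate
Product: 15 tert-butyl (2S)-5-(1,3-dioxolan-2-yl)-3,3-dimethyl-2-{(2R,3E)-1-[(3-oxopentanoyl)oxy]pent-3-en-2-yl}pentanoate
Conditions: 14 (3 equiv), DMAP (0.3 equiv), 4 Å molecular sieves, toluene, 100 °C
Reagents that add atoms: none
Why: Transesterification of a β-keto ester with a primary alcohol, which runs through the acyl ketene and is the usual way to acylate alcohols with β-keto acid units. It installs C7, C8 and C15–C17 on O20.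

Step 8
Reactants: 15
Product: 17 tert-butyl (2S)-5-(1,3-dioxolan-2-yl)-3,3-dimethyl-2-[(3R)-6-oxo-5-propanoyl-3,6-dihydro-2H-pyran-3-yl]pentanoate, via aldehyde 16 (not isolated)
Conditions: O3, CH2Cl2, −78 °C; PPh3; then piperidine (0.1 equiv), AcOH (0.1 equiv), 0 → 25 °C
Reagents that add atoms: none
Why: Ozonolysis of the only C=C bond gives the C9 aldehyde, which condenses with the tethered β-keto ester in an intramolecular Knoevenagel reaction to close the six-membered unsaturated lactone. The buffered amine salt at low temperature should keep β-elimination of the acyloxy group slow compared with ring closure; any epimerisation at C10 is harmless.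

Step 9
Reactants: 17
Product: 18 tert-butyl (2S)-3,3-dimethyl-6-oxo-2-[(3R)-6-oxo-5-propanoyl-3,6-dihydro-2H-pyran-3-yl]hexanoate
Conditions: 1 M aq. HCl, THF, 0 → 25 °C
Reagents that add atoms: water, O
Why: Acid-catalysed hydrolysis of the dioxolane. Dilute acid at or below room temperature should spare the tert-butyl ester and the acyl lactone; 18 is used at once.

Step 10
Reactants: 18
Product: 20 tert-butyl (6S,7R,11S)-11-hydroxy-8,8-dimethyl-3-oxo-4-propanoyl-2-oxaspiro[5.5]undec-4-ene-7-carboxylate (hydroxyl, C20 and ester all cis on ring A), via amidinium dienolate 19 (not isolated)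
Conditions: DBU (1.1 equiv), CH2Cl2, −20 → 0 °C
Reagents that add atoms: none
Why: Intramolecular vinylogous aldol addition, the γ-selective reaction known for dienolates of unsaturated lactones and of alkylidene 1,3-dicarbonyl compounds. DBU removes H10, which is vinylogous to both the lactone and the ketone carbonyl, and a full equivalent converts the electrophilic C8=C9 unit into dienolate 19, so that Michael addition of the aldehyde enolate to C9 should not compete. Ring A closes in the 6-(enolexo)-exo-trig mode by attack of C10 on the aldehyde carbon; attack through C8 would need an eight-membered ring. Proton transfer from the amidinium ion to the alkoxide restores the conjugated acyl lactone, which drives the addition and leaves the C8=C9 dienophile for ring C. C10 is controlled by the C5 centre: in the chair the tert-butyl ester is equatorial and anti to the forming bond, H5 lies in the dienolate plane next to H9, and the planar C9 arm with its acyl group and counter-ion takes the equatorial site while the C20 methylene turns axial, so C20 ends cis and C9 trans to the ester. C1 is controlled by the equatorial placement of the aldehyde oxygen and, since the addition is reversible, by equilibration to the equatorial alcohol cis to C20. The step needs γ- over α-attack, which ring size secures, and attack on one face of C10, which rests only on the C5 centre and is the uncertain element.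

Step 11
Reactants: 20
Product: 21 tert-butyl (6S,7R,11S)-11-acetoxy-8,8-dimethyl-3-oxo-4-propanoyl-2-oxaspiro[5.5]undec-4-ene-7-carboxylate
Conditions: Ac2O, pyridine, DMAP (cat.), CH2Cl2, 0 °C
Reagents that add atoms: acetic anhydride, CC(=O)OC(C)=O
Why: Acylation of the secondary alcohol, done directly after step 10 so that the free hydroxyl cannot take over the lactone acyl group from O20.

Step 12
Reactants: 21; 22 2-(trimethylsilyloxy)buta-1,3-diene
Product: 23 Diels–Alder adduct: 21 with a cis-fused cyclohexene ring C (C8–C14–C13=C12–C11–C9) carrying the trimethylsilyl enol ether at C12; C8 propanoyl cis to H9; C11 and C14 on the C1 face of the lactone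
Conditions: 22 (5 equiv), BHT (cat.), toluene, 100 °C, sealed tube
Reagents that add atoms: none
Why: Diels–Alder reaction of a doubly activated dienophile. The nucleophilic terminus of 22 bonds to the β-carbon C9, which puts the silyloxy group on C12 ("para"); suprafacial addition makes C8 quaternary and fixes C11 and C14 cis. The diene should approach the lactone face that carries the C1 acetate, since the other face is screened by the larger tert-butyl ester on C5; this sets C9 and C8 relative to C10.

Step 13
Reactants: 23
Product: 25 12,15-diketone with ring D closed (C13–C16 bond; bicyclo[3.2.1]octane; C16 as an epimer mixture), via bis(silyl enol ether) 24 (not isolated)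
Conditions: Me3SiOTf, Et3N, CH2Cl2, −40 → 0 °C; then (NH4)2Ce(NO3)6, NaHCO3, MeCN, −20 °C
Reagents that add atoms: none
Why: Soft enolisation of the ethyl ketone (C8 is quaternary, so only C16 can enolise) gives the second silyl enol ether. Tetravalent cerium then effects the known oxidative coupling of silyl enol ethers: C16 adds 5-exo to C13 of the ring enol ether, whose position was fixed by step 12, and loss of both silyl groups gives the 1,4-diketone. The bridge can only form on the face of ring C bearing the C8 acyl group, which fixes C13; the configuration at C16 is left open here and set in step 17.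

Step 14
Reactants: 25
Product: 26 C12 1,3-dithiolane of 25
Conditions: HS(CH2)2SH, BF3·OEt2 (0.3 equiv), CH2Cl2, 0 °C
Reagents that add atoms: ethane-1,2-dithiol, SCCS
Why: Thioketalisation; the cyclohexanone C12 should react in preference to the C15 ketone, which is flanked by the quaternary C8 and the branched C16. The bridgehead C13 rules out furan formation from the 1,4-diketone.

Step 15
Reactants: 26
Product: 27 tert-butyl ester of 30 (C12 methylene; C16 as an epimer mixture)
Conditions: Raney Ni (deactivated with acetone), EtOH, 25 °C
Reagents that add atoms: none
Why: Reductive desulfurisation of the dithiolane (Mozingo reduction) removes the C12 oxygen under neutral conditions; deactivated nickel should leave the hindered ketone, the lactone and the esters.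

Step 16
Reactants: 27
Product: 28 carboxylic acid with C16 as an epimer mixture (30 and its C16 epimer)
Conditions: CF3CO2H/CH2Cl2 (1:4), 0 → 25 °C
Reagents that add atoms: none
Why: Acidolysis of the tert-butyl ester with loss of 2-methylpropene; acetate, lactone and ketone are stable to these conditions.

Step 17
Reactants: 28
Product: 30 CNP0161834.1, 1-acetoxy-15-oxo-6,7-secokauran-7,20-olid-6-oic acid with the C16 methyl group endo (cis to C12), via silyl enol ether silyl ester 29 (not isolated)
Conditions: Me3SiOTf, Et3N, CH2Cl2, 0 → 25 °C; then 1 M aq. HCl, THF, −20 → 0 °C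
Reagents that add atoms: none
Why: The ketone can enolise only toward C16, so silylation gives a single enol ether (the acid is silylated as well and freed again on work-up). Kinetic C-protonation should occur on the exo face of ring D (the side of the one-carbon bridge and H13), which places H16 exo and the methyl group endo, as in 30. No base is used afterwards, so C16 is not scrambled.

## Compound list

1 | (S)-but-3-en-2-ol | C[C@H](O)C=C | starting material
2 | allyloxy(tert-butyl)dimethylsilane | C=CCO[Si](C)(C)C(C)(C)C | starting material
3 | (2S,3E)-5-[(tert-butyldimethylsilyl)oxy]pent-3-en-2-ol | C[C@H](O)/C=C/CO[Si](C)(C)C(C)(C)C | intermediate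
4 | [2-(1,3-dioxolan-2-yl)ethyl]magnesium bromide | Br[Mg]CCC1OCCO1 | starting material
5 | 2,2-dimethyl-5-(propan-2-ylidene)-1,3-dioxane-4,6-dione | CC(C)=C1C(=O)OC(C)(C)OC1=O | starting material
6 | 5-[4-(1,3-dioxolan-2-yl)-2-methylbutan-2-yl]-2,2-dimethyl-1,3-dioxane-4,6-dione | CC1(C)OC(=O)C(C(C)(C)CCC2OCCO2)C(=O)O1 | intermediate
7 | malonic half ester of 3 (2-substituted, mixture at the malonate carbon) | OC(=O)C(C(C)(C)CCC1OCCO1)C(=O)O[C@@H](C)/C=C/CO[Si](C)(C)C(C)(C)C | intermediate (not isolated)
8 | (2S,3E)-5-[(tert-butyldimethylsilyl)oxy]pent-3-en-2-yl 5-(1,3-dioxolan-2-yl)-3,3-dimethylpentanoate | O=C(CC(C)(C)CCC1OCCO1)O[C@@H](C)/C=C/CO[Si](C)(C)C(C)(C)C | intermediate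
9 | (E)-trimethylsilyl ketene acetal of 8 | C[Si](C)(C)O/C(=C/C(C)(C)CCC1OCCO1)O[C@@H](C)/C=C/CO[Si](C)(C)C(C)(C)C | intermediate (not isolated)
10 | trimethylsilyl ester of 11 | C[Si](C)(C)OC(=O)[C@H](C(C)(C)CCC1OCCO1)[C@H](CO[Si](C)(C)C(C)(C)C)/C=C/C | intermediate (not isolated)
11 | (2S)-2-{(2R,3E)-1-[(tert-butyldimethylsilyl)oxy]pent-3-en-2-yl}-5-(1,3-dioxolan-2-yl)-3,3-dimethylpentanoic acid | OC(=O)[C@H](C(C)(C)CCC1OCCO1)[C@H](CO[Si](C)(C)C(C)(C)C)/C=C/C | intermediate
12 | tert-butyl (2S)-2-{(2R,3E)-1-[(tert-butyldimethylsilyl)oxy]pent-3-en-2-yl}-5-(1,3-dioxolan-2-yl)-3,3-dimethylpentanoate | CC(C)(C)OC(=O)[C@H](C(C)(C)CCC1OCCO1)[C@H](CO[Si](C)(C)C(C)(C)C)/C=C/C | intermediate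
13 | tert-butyl (2S)-5-(1,3-dioxolan-2-yl)-2-[(2R,3E)-1-hydroxypent-3-en-2-yl]-3,3-dimethylpentanoate | CC(C)(C)OC(=O)[C@H](C(C)(C)CCC1OCCO1)[C@H](CO)/C=C/C | intermediate
14 | methyl 3-oxopentanoate | CCC(=O)CC(=O)OC | starting material
15 | tert-butyl (2S)-5-(1,3-dioxolan-2-yl)-3,3-dimethyl-2-{(2R,3E)-1-[(3-oxopentanoyl)oxy]pent-3-en-2-yl}pentanoate | CC(C)(C)OC(=O)[C@H](C(C)(C)CCC1OCCO1)[C@H](COC(=O)CC(=O)CC)/C=C/C | intermediate
16 | tert-butyl (2S)-5-(1,3-dioxolan-2-yl)-3,3-dimethyl-2-{(2R)-1-oxo-3-[(3-oxopentanoyl)oxy]propan-2-yl}pentanoate | CC(C)(C)OC(=O)[C@H](C(C)(C)CCC1OCCO1)[C@H](COC(=O)CC(=O)CC)C=O | intermediate (not isolated)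
17 | tert-butyl (2S)-5-(1,3-dioxolan-2-yl)-3,3-dimethyl-2-[(3R)-6-oxo-5-propanoyl-3,6-dihydro-2H-pyran-3-yl]pentanoate | CC(C)(C)OC(=O)[C@H](C(C)(C)CCC1OCCO1)[C@@H]2COC(=O)C(C(=O)CC)=C2 | intermediate
18 | tert-butyl (2S)-3,3-dimethyl-6-oxo-2-[(3R)-6-oxo-5-propanoyl-3,6-dihydro-2H-pyran-3-yl]hexanoate | O=CCCC(C)(C)[C@@H](C(=O)OC(C)(C)C)[C@@H]1COC(=O)C(C(=O)CC)=C1 | intermediate
19 | 1,8-diazabicyclo[5.4.0]undec-7-enium dienolate of 18 (C10 planar) | O=CCCC(C)(C)[C@@H](C(=O)OC(C)(C)C)C1=CC(C(=O)CC)=C([O-])OC1.C1CCC2=[NH+]CCCN2CC1 | intermediate (not isolated)
20 | tert-butyl (6S,7R,11S)-11-hydroxy-8,8-dimethyl-3-oxo-4-propanoyl-2-oxaspiro[5.5]undec-4-ene-7-carboxylate | O[C@H]1CCC(C)(C)[C@@H](C(=O)OC(C)(C)C)[C@@]12COC(=O)C(C(=O)CC)=C2 | intermediate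
21 | tert-butyl (6S,7R,11S)-11-acetoxy-8,8-dimethyl-3-oxo-4-propanoyl-2-oxaspiro[5.5]undec-4-ene-7-carboxylate | CC(=O)O[C@H]1CCC(C)(C)[C@@H](C(=O)OC(C)(C)C)[C@@]12COC(=O)C(C(=O)CC)=C2 | intermediate
22 | 2-(trimethylsilyloxy)buta-1,3-diene | C=CC(=C)O[Si](C)(C)C | starting material
23 | Diels–Alder adduct: 21 with cis-fused cyclohexene ring C, C12 trimethylsilyl enol ether (C12=C13), C8 propanoyl cis to H9, C11 and C14 on the C1 face | CC(=O)O[C@H]1CCC(C)(C)[C@@H](C(=O)OC(C)(C)C)[C@@]12COC(=O)[C@@]3(C(=O)CC)CC=C(O[Si](C)(C)C)C[C@@H]23 | intermediate
24 | bis(trimethylsilyl enol ether): 23 with the propanoyl group as its (Z)-enol ether (C15=C16) | CC(=O)O[C@H]1CCC(C)(C)[C@@H](C(=O)OC(C)(C)C)[C@@]12COC(=O)[C@@]3(/C(O[Si](C)(C)C)=C/C)CC=C(O[Si](C)(C)C)C[C@@H]23 | intermediate (not isolated)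
25 | tert-butyl 1-acetoxy-12,15-dioxo-6,7-secokauran-7,20-olid-6-oate (C16 epimer mixture) | CC(=O)O[C@H]1CCC(C)(C)[C@@H](C(=O)OC(C)(C)C)[C@@]12COC(=O)[C@@]13C[C@@H](C(=O)C[C@H]12)C(C)C3=O | intermediate
26 | C12 1,3-dithiolane of 25 (C16 epimer mixture) | CC(=O)O[C@H]1CCC(C)(C)[C@@H](C(=O)OC(C)(C)C)[C@@]12COC(=O)[C@@]13C[C@@H](C4(SCCS4)C[C@H]12)C(C)C3=O | intermediate
27 | tert-butyl 1-acetoxy-15-oxo-6,7-secokauran-7,20-olid-6-oate (C16 epimer mixture) | CC(=O)O[C@H]1CCC(C)(C)[C@@H](C(=O)OC(C)(C)C)[C@@]12COC(=O)[C@@]13C[C@@H](CC[C@H]12)C(C)C3=O | intermediate
28 | 1-acetoxy-15-oxo-6,7-secokauran-7,20-olid-6-oic acid (C16 epimer mixture) | CC(=O)O[C@H]1CCC(C)(C)[C@@H](C(=O)O)[C@@]12COC(=O)[C@@]13C[C@@H](CC[C@H]12)C(C)C3=O | intermediate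
29 | trimethylsilyl ester of 28 with the C15 ketone as its trimethylsilyl enol ether (C15=C16) | CC(=O)O[C@H]1CCC(C)(C)[C@@H](C(=O)O[Si](C)(C)C)[C@@]12COC(=O)[C@@]13C[C@@H](CC[C@H]12)C(C)=C3O[Si](C)(C)C | intermediate (not isolated)
30 | CNP0161834.1: 1-acetoxy-15-oxo-6,7-secokauran-7,20-olid-6-oic acid, C16 methyl endo (cis to C12) | CC(=O)O[C@H]1CCC(C)(C)[C@@H](C(=O)O)[C@@]12COC(=O)[C@@]13C[C@@H](CC[C@H]12)[C@@H](C)C3=O | target

## Step count and least certain steps

Total step count: 17. Longest linear sequence: 16 steps (steps 2–17; the branch through step 1 and steps 3–17 is equally long).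

**Step 10 (key step).** The most likely failure is attack of C1 on the wrong face of the planar C10. The two lactone arms at C10 (the planar CH of C9 and the CH2 of C20) differ little in size, and the one that turns axial decides the spiro configuration; it is not certain that C20 is that arm. Two further risks are incomplete conversion through retro-aldol cleavage, and transfer of the lactone acyl group from O20 to the new C1 alkoxide under base. The fallback replaces the base-mediated dienolate addition by a Lewis-acid carbonyl-ene closure of the neutral tautomer, with a different control element. It sets out from 18, which a catalytic amount of Et3N (CH2Cl2, 0 °C) equilibrates with its β,γ-unsaturated tautomer tert-butyl (2R)-3,3-dimethyl-6-oxo-2-(6-oxo-5-propanoyl-5,6-dihydro-2H-pyran-3-yl)hexanoate F1. Treatment with MgBr2·OEt2 (CH2Cl2, −40 → 0 °C) should then bring about an intramolecular carbonyl-ene (Conia-type) cyclisation, in which the enolised C8 hydrogen passes to the aldehyde oxygen as C10 bonds to C1. No free alkoxide is formed. Magnesium bridging the aldehyde oxygen and the ester carbonyl holds both axial on the chair, so in this mode the desired configuration results when the planar C9 arm is axial, the opposite requirement to that of step 10. The fallback comes back to the route at 20.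

**Step 12.** The Diels–Alder reaction may be slow at C9, which is next to the spiro quaternary carbon. The propanoyl enone could then react as an oxadiene at the enol ether bond of 22, or 22 could decompose; addition to the C5 face of the lactone would erode the selectivity. The fallback uses a more nucleophilic diene and a reduction. It sets out from 21: (E)-1-methoxy-3-(trimethylsilyloxy)buta-1,3-diene (toluene, 60 °C) should give the 14-methoxy-12-(trimethylsilyloxy) cycloadduct F2. Dilute HCl in THF then removes methanol and the silyl group to give the cyclohex-13-en-12-one F3. Conjugate reduction with KBH(s-Bu)3 (THF, −78 °C) and trapping of the C12 enolate with Me3SiCl delivers the C12=C13 enol ether regiospecifically. The fallback comes back to the route at 23.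

**Step 13.** The carbon C16 has to bond to C13 within a five-membered ring that contains its own carbonyl carbon C15, an unfavourable alignment. Oxidation may therefore end in simple desilylation to the uncoupled diketone, in oxygenation at C13 or C16, or in intermolecular coupling. The fallback is a polar closure in which C13 is the enolate carbon (its carbonyl outside the new ring) and C16 the electrophile. It sets out from 21: Me3SiOTf/Et3N gives the silyl dienol ether F4 of the propanoyl group, and N-bromosuccinimide (THF, −78 °C) converts it into the 2-bromopropanoyl lactone F5. Cycloaddition with 22 as in step 12 gives the bromo ketone enol ether F6. Bu4NF (THF, −78 °C) then frees the C12 enolate, which displaces bromide at C16 in a 5-exo-tet alkylation. The fallback comes back to the route at 25.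

**Step 17.** Protonation of the tetrasubstituted enol ether may occur on both faces, or enol ether formation at the hindered ketone may be incomplete, which would leave the more stable exo-methyl epimer. The fallback sets C16 by hydrogenation instead of protonation. It sets out from 28 and forms 29 as in step 17; oxidation with Pd(OAc)2 (divalent palladium, MeCN, 25 °C) should give the 16-methylene-15-ketone F7, since only the C17 hydrogens can be eliminated (C13 is a bridgehead). Hydrogenation over Pd/C (EtOAc, 1 atm H2) should deliver hydrogen to the exo face of the exocyclic enone and so place the methyl group endo. The fallback comes back to the route at 30.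

## Further compounds

F1 | step 10 | tert-butyl (2R)-3,3-dimethyl-6-oxo-2-(6-oxo-5-propanoyl-5,6-dihydro-2H-pyran-3-yl)hexanoate (β,γ-unsaturated tautomer of 18, C8 epimers) | O=CCCC(C)(C)[C@@H](C(=O)OC(C)(C)C)C1=CC(C(=O)CC)C(=O)OC1
F2 | step 12 | cycloadduct of 21 with 14-methoxy and 12-(trimethylsilyloxy) groups (C12=C13, mixture at C14) | CC(=O)O[C@H]1CCC(C)(C)[C@@H](C(=O)OC(C)(C)C)[C@@]12COC(=O)[C@@]3(C(=O)CC)C(OC)C=C(O[Si](C)(C)C)C[C@@H]23
F3 | step 12 | cyclohex-13-en-12-one from F2 (C12 ketone, C13=C14) | CC(=O)O[C@H]1CCC(C)(C)[C@@H](C(=O)OC(C)(C)C)[C@@]12COC(=O)[C@@]3(C(=O)CC)C=CC(=O)C[C@@H]23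
F4 | step 13 | trimethylsilyl dienol ether of 21 (C15=C16) | CC(=O)O[C@H]1CCC(C)(C)[C@@H](C(=O)OC(C)(C)C)[C@@]12COC(=O)C(C(O[Si](C)(C)C)=CC)=C2
F5 | step 13 | 2-bromopropanoyl analogue of 21 (mixture at C16) | CC(=O)O[C@H]1CCC(C)(C)[C@@H](C(=O)OC(C)(C)C)[C@@]12COC(=O)C(C(=O)C(C)Br)=C2
F6 | step 13 | 2-bromopropanoyl analogue of 23 (mixture at C16) | CC(=O)O[C@H]1CCC(C)(C)[C@@H](C(=O)OC(C)(C)C)[C@@]12COC(=O)[C@@]3(C(=O)C(C)Br)CC=C(O[Si](C)(C)C)C[C@@H]23
F7 | step 17 | 1-acetoxy-15-oxo-6,7-secokaur-16-en-7,20-olid-6-oic acid (16-methylene ketone) | CC(=O)O[C@H]1CCC(C)(C)[C@@H](C(=O)O)[C@@]12COC(=O)[C@@]13C[C@@H](CC[C@H]12)C(=C)C3=O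
A1 | alternative 1 | trans-anti-trans tricyclic methyl ester with C6=C7, C1 silyl ether and C13 dioxolane | C[Si](C)(C(C)(C)C)O[C@H]1CCC(C)(C)[C@H]2C=C[C@@H]3CC4(OCCO4)CC[C@H]3[C@]12C(=O)OC
A2 | alternative 2 | C1–O–Si–C20 siloxane with quaternary C10 and complete rings C and D | C[Si]5(C)O[C@H]1CCC(C)(C)[C@@H](C(=O)OC(C)(C)C)[C@]1(C5)[C@@H]2CC[C@@H]3C[C@@]2(C(=O)OC)C(=O)[C@@H]3C
A3 | alternative 3 | ring C cyclohexene carboxylic acid attached to ring A at C9 | C[Si](C)(C(C)(C)C)O[C@H]1CCC(C)(C)[C@@H](C(=O)OC(C)(C)C)[C@]1(COCc2ccc(OC)cc2)[C@@H]3C=C[C@@H](C(C)=C)C[C@@H]3C(=O)O
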